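All runs are calculated for substances that don't exist.

The summer flask began by using substrate 12.9 times faster per mole of coupling partner than the dawn flask, so heat looked like a plain gain. I asked what would have to be true for the hottest flask to win.

| setting | dawn | summer | midnight | south-west | west | east | north-east |
|---|---|---|---|---|---|---|---|
| substrate | 0.25 M | 0.25 M | 0.50 M | 0.25 M | 0.25 M | 0.25 M | 0.25 M |
| coupling partner | 0.25 M | 1 M | 0.50 M | 0.500 M | 0.500 M | 0.500 M | 0.500 M |
| temperature | 0 °C | 50 °C | 0 °C | 35 °C | 65 °C | 95 °C | 5 °C |
| remark | run made earlier | run made earlier | run made earlier |  |  |  |  |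
| time |  |  |  | 25 min | 25 min | 25 min | 25 min |

- dawn (time / min: target / %, substrate / %): 15.0: 12.2, 87.4; 30.0: 18.9, 77.2; 50.0: 30.1, 66.9; 60.0: 33.1, 62.3; 80.0: 35.9, 56.6; 120: 44.9, 49.0
- summer (time / min: target / %, substrate / %): 0.500: 15.1, 79.3; 1.33: 31.5, 61.7; 3.00: 45.5, 43.8; 4.00: 51.2, 39.1; 6.00: 57.7, 32.0; 8.00: 59.0, 26.4; 10.0: 63.0, 24.4
- midnight (time / min: target / %, substrate / %): 25.0: 27.2, 66.7; 50.0: 41.8, 52.7; 60.0: 44.9, 48.2; 80.0: 51.0, 43.0; 120: 55.9, 36.6

(readings scatter by 1 percentage point)

- which flask leads in amount of target, in percent of the substrate charged ("all alike" within 1.5 percentage points) (south-west / west / east / north-east / all alike)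
- how much target is there at the end, in percent of the substrate charged: south-west
- how much target is there at the end, in percent of the substrate charged: west
- how much target is there at the end, in percent of the substrate charged: east
- how much target is there at the end, in percent of the substrate charged: north-east

In summer the pseudo-first-order rate of substrate loss was 0.464 min⁻¹ at the first reading, but 0.0786 min⁻¹ over the last stretch. Yet coupling had taken 0.189 M of the 1 M of partner charged. So I supposed that partner was also lost in pairs, which makes the reciprocal of [partner] climb linearly, at 0.887 min⁻¹ relative to its start.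

I called ρ the waste ratio, the pairwise loss constant, counted in partner lost, over the coupling constant, and read 1.91 from summer. With b the starting [partner]/[substrate], dividing the two rate laws removes time. With ρ held constant through a run, the fraction of substrate left when partner is gone is (1 + (ρ − 1)b) raised to 1/(1 − ρ).

For b = 2.00, substrate is consumed completely only if ρ stands at 0.500 or below, and summer read 1.91. At that reading the rule leaves 32.1% of the substrate. With summer's last reading of 83.3% of lost substrate found as target, my estimate of target at that point is 56.6%. Carrying summer's ρ over to west unchanged was an assumption, and on it I took that as my rough figure for west. Supposing further that ρ rises with heat, I expected less in east and the lead in south-west.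

The forecast named south-west, with 52%, 37%, 23% and 36% for south-west, west, east and north-east, holding that “heat lowers the attainable conversion”.

The flasks gave 60.1%, 55.3%, 40.2% and 36.7% in that order, so south-west led.

    substrate + coupling partner ⇌ intermediate (K = 0.0640 L mol⁻¹, k = 0.340 L mol⁻¹ min⁻¹, Ea = 49.0 kJ mol⁻¹, ΔH = −41.0 kJ mol⁻¹)
    intermediate → target (k = 0.920 min⁻¹, Ea = 76.0 kJ mol⁻¹)
    2 coupling partner → self-condensation product (k = 0.00890 L mol⁻¹ min⁻¹, Ea = 60.0 kJ mol⁻¹)
    intermediate → side product (k = 0.120 min⁻¹, Ea = 81.0 kJ mol⁻¹)
    intermediate → decomposed reagent (k = 0.0110 min⁻¹, Ea = 89.0 kJ mol⁻¹)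
    (constants at 5 °C)

West held 30.3% substrate after 250 min against my 32.1%, with partner, its limiting reagent, at 0%. East held 49.0% of substrate with partner at 0% by 25.0 min; a ρ chosen to fit that flask, 3.50, gives 48.8% and stands above summer's 1.91. The main reason for east's shortfall of target was the backward run from intermediate: without it, east gave 78.8% of target instead of 40.2%.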